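**Retrosynthetic overview**

- Target 32 comes from exocyclic enone 30 (1,2-reduction at C9, phenol deacetylation), 30 from ketone 24 (C8 methylenation), and 24 from the trans-fused 4,9-diketone 15, whose C6 silyl group is a masked hydroxyl (isopropyl addition at C4, C–Si to C–O, esterification).
- Structural feature used: the oxygens on C4 and C9 are 1,5-related through C5, C1 and C10, so 15 is the retro-aldol product of a cyclobutanol with a temporary C5–C9 bond. That cyclobutane (C5, C1, C10, C9) is the intramolecular [2+2] photoadduct of the ring enol C5=C9 of a 2-acylcyclopentanone (ring C5–C6–C7–C8–C9) with the 1,1-disubstituted C1=C10 alkene of its own acyl chain.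
- Ring order: the bought cyclopentenone ring (C5 to C9) comes first; the photocycloaddition closes the five-membered ring C1–C2–C3–C4–C5 and the cyclobutane; the retro-aldol merges cyclobutane and cyclopentanone into the seven-membered ring.
- Stereochemistry: C6 from an enantioselective conjugate silylation; C1 from photoaddition anti to silicon; C5 by equilibration next to the C4 ketone; C4 and C9 by additions anti to the C1 methyl.

Key step: step 6

Remark on the chemistry: atom labels follow daucane numbering (C1 quaternary methyl-bearing fusion carbon, C4 isopropyl carbinol, C5 fusion CH, C6 ester carbon, C8 methylene-bearing carbon, C9 secondary carbinol, C10 the CH2 between C1 and C9), and the enantiomer of the chiral N-heterocyclic carbene ligand in step 3 is assumed to be the one that gives the (S)-configured C–Si carbon.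

**Route**

Step 1
Reactants: 1 4-methylpent-4-enoic acid
Product: 2 4-methylpent-4-en-1-ol
Conditions: LiAlH4, Et2O, 0 °C to rt; aqueous work-up
Reagents that add atoms: none
Why: Hydride reduction of a carboxylic acid to the primary alcohol, which leaves the isolated 1,1-disubstituted alkene untouched.

Step 2
Reactants: 2 4-methylpent-4-en-1-ol
Product: 3 4-methylpent-4-enal
Conditions: TEMPO (cat.), PhI(OAc)2, CH2Cl2, rt
Reagents that add atoms: none
Why: Nitroxyl-catalysed oxidation stops at the aldehyde and allows the volatile product to be used as a solution without over-oxidation or alkene migration.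

Step 3
Reactants: 4 cyclopent-2-en-1-one; 5 (dimethylphenylsilyl)boronic acid pinacol ester; 3 4-methylpent-4-enal
Product: 8 (2S,3S)-3-[dimethyl(phenyl)silyl]-2-(1-hydroxy-4-methylpent-4-en-1-yl)cyclopentan-1-one (2,3-trans, carbinol epimers), via boron enolate 6 (not isolated), via boron aldolate 7 (not isolated)
Conditions: CuCl (2 mol %), enantiopure imidazolinium salt (NHC precursor, 2.2 mol %), NaOtBu (4.5 mol %), 5 (0.95 equiv), THF, −78 °C; then 3, −78 to −20 °C; aq. NH4Cl
Reagents that add atoms: none
Why: Copper-catalysed enantioselective conjugate silyl transfer from the Si–B reagent sets the C–Si carbon (future C6) under ligand control, and the regiodefined boron enolate is trapped in an aldol addition at the carbon next to the silyl carbon (future C5), trans to silicon; the silylborane is kept limiting so that no silylcopper species remains to add to the aldehyde.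

Step 4
Reactants: 8 the silyl aldol
Product: 9 (3S)-3-[dimethyl(phenyl)silyl]-2-(4-methylpent-4-enoyl)cyclopentan-1-one, drawn as its ring enol
Conditions: Dess–Martin periodinane, NaHCO3, CH2Cl2, 0 °C to rt
Reagents that add atoms: none
Why: Periodinane oxidation of a β-hydroxy ketone to the β-diketone under buffered conditions; the carbinol and C5 centres are erased, so the epimer mixture of 8 converges and only the C6 centre remains.

Step 5
Reactants: 9 the enolised 2-acylcyclopentanone
Product: 10 benzyl (3S)-3-[dimethyl(phenyl)silyl]-2-(4-methylpent-4-enoyl)cyclopent-1-en-1-yl carbonate (endocyclic enol carbonate)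
Conditions: BnOCOCl, pyridine, CH2Cl2, 0 °C
Reagents that add atoms: benzyl chloroformate, O=C(Cl)OCc1ccccc1
Why: O-acylation of the enolised β-diketone is expected at the ring oxygen, which is remote from the silyl group whereas the side-chain oxygen lies next to it, giving the vinylogous carbonate with the C5=C9 double bond fixed inside the five-membered ring.

Step 6
Reactants: 10 the endocyclic enol benzyl carbonate
Product: 11 tricyclic photoadduct: benzyl carbonate of the C9 cyclobutanol, cyclobutane C5–C1–C10–C9 cis-fused both to the silylated cyclopentane (C5–C6–C7–C8–C9) and to the cyclopentanone (C1–C2–C3–C4–C5), C1 bonded to the face of C5 opposite silicon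
Conditions: hν (medium-pressure Hg lamp, Pyrex filter), degassed cyclohexane (0.01 M), rt
Reagents that add atoms: none
Why: Excitation of the vinylogous carbonate chromophore C4(=O)–C5=C9(OCO2Bn) and intersystem crossing give a triplet that adds stepwise to the tethered C1=C10 alkene, the closest known reaction type being the intramolecular de Mayo (enone–alkene [2+2]) photocycloaddition of enol carbonates of 2-acylcyclopentanones. The cyclopentanone ring C1–C2–C3–C4–C5 closes first by 1,5 (5-exo-trig) bonding of C5 to C1, as the three-atom tether C4–C3–C2 dictates, and the 1,4-biradical at C9 and C10 then collapses to the C9–C10 bond, closing the cyclobutane by radical recombination. C5 and C9 become quaternary with the cyclobutane necessarily cis-fused to both five-membered rings, and the alkene is expected to add to the face of C5=C9 opposite the allylic C6 dimethylphenylsilyl group, which fixes the new quaternary C1 relative to C6. The step needs straight rather than crossed regiochemistry, which the tether length secures and which a 1,1-disubstituted alkene tolerates, and anti facial selectivity, which the bulky silyl group next to the first-formed bond secures. Holding the enol in the ring as the carbonate excludes reaction through the exocyclic enol tautomer, and the Pyrex filter keeps the phenylsilane and the product ketone from absorbing strongly.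

Step 7
Reactants: 11 the tricyclic photoadduct
Product: 15 trans-fused 6-[dimethyl(phenyl)silyl]-1-methylhydroazulene-4,9-dione (C5–H anti to the C1 methyl and syn to the C6 silyl group), via hydrogen carbonate 12 (not isolated), via cyclobutanol 13 (not isolated), via epimeric diketone 14 (not isolated)
Conditions: H2 (1 atm), Pd/C, EtOAc, rt; filter; then DBU (0.2 equiv), toluene, rt
Reagents that add atoms: none
Why: Hydrogenolysis of the benzyl carbonate and loss of CO2 unmask the C9 cyclobutanol, whose retro-aldol cleavage of C5–C9 (driven by ring strain and formation of the C4 enol) opens the seven-membered ring; base then equilibrates C5 next to the C4 ketone toward the epimer expected to be favoured, in which the seven-membered ring carries C4 and the silyl group trans and both pseudo-equatorial.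

Step 8
Reactants: 15 the trans-fused 4,9-diketone
Product: 16 C9 ethylene ketal of 15 (C4 ketone free)
Conditions: TMSOCH2CH2OTMS, TMSOTf (cat.), CH2Cl2, −78 to −30 °C; pyridine quench
Reagents that add atoms: 1,2-bis(trimethylsilyloxy)ethane, C[Si](C)(C)OCCO[Si](C)(C)C
Why: Low-temperature silyl-triflate-catalysed ketalisation discriminates kinetically for the C9 carbonyl flanked by two methylenes over the C4 carbonyl, which is shielded by the ring-fusion carbon, the quaternary C1 and the silyl group, and it is not acidic enough to cleave the aryl–silicon bond.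

Step 9
Reactants: 16 the C9 ketal ketone; 17 isopropylmagnesium chloride
Product: 18 C4 isopropyl carbinol, C9 ethylene ketal (C4–OH cis to the C1 methyl, isopropyl cis to C5–H)
Conditions: 17, anhydrous CeCl3, THF, −78 to 0 °C; aq. NH4Cl
Reagents that add atoms: none
Why: The organocerium reagent suppresses enolisation and β-hydride reduction of the hindered cyclopentanone, and addition is expected on the face of C5–H, opposite the pseudo-axial C1 methyl, which sets C4 as the (4R) carbinol.

Step 10
Reactants: 18 the silyl carbinol
Product: 21 4,6-diol, C9 ethylene ketal (C6–OH in the position the silicon occupied), via acetoxysilane 19 (not isolated), via silyl ether 20 (not isolated)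
Conditions: Hg(OAc)2, AcOOH in AcOH, NaOAc, rt
Reagents that add atoms: peracetic acid, CC(=O)OO
Why: One-pot Fleming–Tamao oxidation, in which ipso-mercuriodesilylation removes the phenyl group and peracid-induced 1,2-migration from silicon to oxygen converts C–Si into C–O with retention at C6; the ketal stays on so that no ketone is exposed to the peracid, and the acetate buffer protects ketal and tertiary carbinol.

Step 11
Reactants: 21 the 4,6-diol; 22 4-acetoxybenzoic acid
Product: 23 C6 4-acetoxybenzoate, C9 ethylene ketal
Conditions: DCC, DMAP (cat.), CH2Cl2, 0 °C to rt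
Reagents that add atoms: none
Why: Steglich esterification acylates the secondary C6 hydroxyl only, because the tertiary C4 carbinol is too hindered to react, and doing it before ketal removal avoids hemiketal formation between a free C9 ketone and the hydroxyls.

Step 12
Reactants: 23 the ester ketal
Product: 24 C6 4-acetoxybenzoate with free C9 ketone
Conditions: 1 M HCl, THF, rt
Reagents that add atoms: water, O
Why: Mild aqueous acid hydrolyses the dioxolane, while the aryl acetate, the benzoate and the tertiary carbinol are stable to these conditions.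

Step 13
Reactants: 24 the C9 ketone
Product: 25 C8=C9 trimethylsilyl enol ether with the C4 hydroxyl also silylated
Conditions: TMSOTf (2.5 equiv), Et3N, CH2Cl2, 0 °C
Reagents that add atoms: trimethylsilyl trifluoromethanesulfonate, C[Si](C)(C)OS(=O)(=O)C(F)(F)F
Why: Soft enolisation spares both esters, which an amide base would attack at the aryl acetate, and the amine should remove the accessible C8 proton rather than the neopentyl C10 proton next to quaternary C1; the tertiary hydroxyl is silylated at the same time.

Step 14
Reactants: 25 the silyl enol ether; 26 dimethylmethylideneammonium iodide (Eschenmoser's salt)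
Product: 28 C8 dimethylaminomethyl ketone (Mannich base, C8 epimers) with free C4 hydroxyl, via silylated Mannich base 27 (not isolated)
Conditions: 26, CH2Cl2, rt; then 1 M HCl, THF, 0 °C; aq. NaHCO3
Reagents that add atoms: none
Why: Mannich reaction of the regiodefined enol ether with the preformed iminium salt places the aminomethyl group on C8 only, and the brief acid treatment cleaves the tertiary trimethylsilyl ether.

Step 15
Reactants: 28 the Mannich base
Product: 30 C8 exocyclic enone (8-methylene-9-ketone, C6 4-acetoxybenzoate), via ammonium iodide 29 (not isolated)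
Conditions: MeI, CH2Cl2, rt; then aq. NaHCO3, CH2Cl2, rt
Reagents that add atoms: none
Why: Quaternisation turns the amine into a leaving group, and bicarbonate-induced β-elimination gives the α-methylene ketone under conditions too mild to cleave the aryl acetate or to move the double bond into the ring.

Step 16
Reactants: 30 the exocyclic enone
Product: 31 (9R) allylic alcohol, C6 4-acetoxybenzoate
Conditions: NaBH4, CeCl3·7H2O, MeOH, −78 °C
Reagents that add atoms: none
Why: Luche reduction gives 1,2-reduction only, and hydride is expected to attack the C9 carbonyl from the face opposite the 1,3-related pseudo-axial C1 methyl, placing the hydroxyl cis to that methyl as the target requires; any phenolic acetate lost here is simply carried into step 17.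

Step 17
Reactants: 31 the allylic alcohol acetate
Product: 32 target, (1R,4R,5S,6S,9R)-4,9-dihydroxydauc-8(14)-en-6-yl 4-hydroxybenzoate
Conditions: pyrrolidine, CH2Cl2, 0 °C
Reagents that add atoms: none
Why: Aminolysis removes the activated phenolic acetate far faster than it attacks the hindered alkyl 4-hydroxybenzoate, and no Michael acceptor remains at this stage.

**Compound list**

1 | 4-methylpent-4-enoic acid | C=C(C)CCC(=O)O | starting material
2 | 4-methylpent-4-en-1-ol | C=C(C)CCCO | intermediate
3 | 4-methylpent-4-enal | C=C(C)CCC=O | intermediate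
4 | cyclopent-2-en-1-one | O=C1C=CCC1 | starting material
5 | (dimethylphenylsilyl)boronic acid pinacol ester | C[Si](C)(c1ccccc1)B1OC(C)(C)C(C)(C)O1 | starting material
6 | pinacolboron enolate of (S)-3-[dimethyl(phenyl)silyl]cyclopentanone, enolate C=C toward the silyl carbon | C[Si](C)(c1ccccc1)[C@H]1CCC(OB2OC(C)(C)C(C)(C)O2)=C1 | intermediate (not isolated)
7 | O-pinacolboryl aldolate of 8 | C=C(C)CCC(OB1OC(C)(C)C(C)(C)O1)[C@H]1C(=O)CC[C@@H]1[Si](C)(C)c1ccccc1 | intermediate (not isolated)
8 | (2S,3S)-3-[dimethyl(phenyl)silyl]-2-(1-hydroxy-4-methylpent-4-en-1-yl)cyclopentan-1-one, carbinol epimers | C=C(C)CCC(O)[C@H]1C(=O)CC[C@@H]1[Si](C)(C)c1ccccc1 | intermediate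
9 | (3S)-3-[dimethyl(phenyl)silyl]-2-(4-methylpent-4-enoyl)cyclopentan-1-one, ring enol form | C=C(C)CCC(=O)C1=C(O)CC[C@@H]1[Si](C)(C)c2ccccc2 | intermediate
10 | benzyl (3S)-3-[dimethyl(phenyl)silyl]-2-(4-methylpent-4-enoyl)cyclopent-1-en-1-yl carbonate | C=C(C)CCC(=O)C1=C(OC(=O)OCc2ccccc2)CC[C@@H]1[Si](C)(C)c3ccccc3 | intermediate
11 | tricyclic cyclobutane photoadduct, C9 benzyl carbonate, C4 ketone, C6 silyl anti to the C5–C1 bond | C1C[C@H]([Si](C)(C)c4ccccc4)[C@]23[C@](C)(CCC2=O)C[C@@]13OC(=O)OCc5ccccc5 | intermediate
12 | C9 hydrogen carbonate of the photoadduct | C1C[C@H]([Si](C)(C)c4ccccc4)[C@]23[C@](C)(CCC2=O)C[C@@]13OC(=O)O | intermediate (not isolated)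
13 | C9 cyclobutanol of the photoadduct | C1C[C@H]([Si](C)(C)c4ccccc4)[C@]23[C@](C)(CCC2=O)C[C@@]13O | intermediate (not isolated)
14 | 6-silyl-1-methylhydroazulene-4,9-dione as C5 epimer mixture | C1C[C@H]([Si](C)(C)c3ccccc3)C2[C@](C)(CCC2=O)CC1=O | intermediate (not isolated)
15 | trans-fused 6-[dimethyl(phenyl)silyl]-1-methylhydroazulene-4,9-dione (1R,5S,6S pattern of the target) | C1C[C@H]([Si](C)(C)c3ccccc3)[C@@H]2[C@](C)(CCC2=O)CC1=O | intermediate
16 | C9 ethylene ketal of 15 | C1C[C@H]([Si](C)(C)c3ccccc3)[C@@H]2[C@](C)(CCC2=O)CC14OCCO4 | intermediate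
17 | isopropylmagnesium chloride | CC(C)[Mg]Cl | starting material
18 | C4 isopropyl carbinol, C6 silyl, C9 ethylene ketal | C1C[C@H]([Si](C)(C)c4ccccc4)[C@@H]2[C@](C)(CC[C@@]2(O)C(C)C)CC13OCCO3 | intermediate
19 | C6 acetoxydimethylsilyl analogue of 18 | C1C[C@H]([Si](C)(C)OC(C)=O)[C@@H]2[C@](C)(CC[C@@]2(O)C(C)C)CC13OCCO3 | intermediate (not isolated)
20 | C6 acetoxydimethylsilyl ether | C1C[C@H](O[Si](C)(C)OC(C)=O)[C@@H]2[C@](C)(CC[C@@]2(O)C(C)C)CC13OCCO3 | intermediate (not isolated)
21 | 4,6-diol, C9 ethylene ketal | C1C[C@H](O)[C@@H]2[C@](C)(CC[C@@]2(O)C(C)C)CC13OCCO3 | intermediate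
22 | 4-acetoxybenzoic acid | CC(=O)Oc1ccc(cc1)C(=O)O | starting material
23 | C6 4-acetoxybenzoate, C9 ethylene ketal | C1C[C@H](OC(=O)c3ccc(OC(C)=O)cc3)[C@@H]2[C@](C)(CC[C@@]2(O)C(C)C)CC14OCCO4 | intermediate
24 | C6 4-acetoxybenzoate, C9 ketone | C1C[C@H](OC(=O)c3ccc(OC(C)=O)cc3)[C@@H]2[C@](C)(CC[C@@]2(O)C(C)C)CC1=O | intermediate
25 | C8=C9 trimethylsilyl enol ether, C4 trimethylsilyl ether | C[Si](C)(C)OC1=CC[C@H](OC(=O)c3ccc(OC(C)=O)cc3)[C@@H]2[C@](C)(CC[C@@]2(O[Si](C)(C)C)C(C)C)C1 | intermediate
26 | dimethylmethylideneammonium iodide (Eschenmoser's salt) | C=[N+](C)C.[I-] | starting material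
27 | C8 dimethylaminomethyl ketone, C4 trimethylsilyl ether | CN(C)CC1C[C@H](OC(=O)c3ccc(OC(C)=O)cc3)[C@@H]2[C@](C)(CC[C@@]2(O[Si](C)(C)C)C(C)C)CC1=O | intermediate (not isolated)
28 | C8 dimethylaminomethyl ketone, free C4 hydroxyl (C8 epimers) | CN(C)CC1C[C@H](OC(=O)c3ccc(OC(C)=O)cc3)[C@@H]2[C@](C)(CC[C@@]2(O)C(C)C)CC1=O | intermediate
29 | C8 trimethylammoniomethyl ketone iodide | C[N+](C)(C)CC1C[C@H](OC(=O)c3ccc(OC(C)=O)cc3)[C@@H]2[C@](C)(CC[C@@]2(O)C(C)C)CC1=O.[I-] | intermediate (not isolated)
30 | C8 exocyclic enone, C6 4-acetoxybenzoate | C=C1C[C@H](OC(=O)c3ccc(OC(C)=O)cc3)[C@@H]2[C@](C)(CC[C@@]2(O)C(C)C)CC1=O | intermediate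
31 | (9R) allylic alcohol, C6 4-acetoxybenzoate | C=C1C[C@H](OC(=O)c2ccc(OC(C)=O)cc2)[C@@H]2[C@](C)(CC[C@@]2(O)C(C)C)C[C@H]1O | intermediate
32 | (1R,4R,5S,6S,9R)-4,9-dihydroxydauc-8(14)-en-6-yl 4-hydroxybenzoate (CNP0164257.2) | C=C1C[C@H](OC(=O)c2ccc(O)cc2)[C@@H]2[C@](C)(CC[C@@]2(O)C(C)C)C[C@H]1O | target

**Step count and risks**

Total step count: 17. Longest linear sequence: 17 steps, from 4-methylpent-4-enoic acid 1 (15 steps from cyclopent-2-en-1-one 4).

Steps most likely to fail:

1. Step 7. The epimerisation at C5 may settle on the cis-fused epimer, or protonation of the C4 enol may stay under kinetic control anti to silicon, leaving C5–H on the wrong face. The fallback sets C5 by a syn hydroboration instead of an enolate equilibration; it sets out from epimeric diketone 14, isolated after the hydrogenolysis without the base treatment, and comes back to the route at diol 21.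
   - 14 is ketalised as in step 8 to the epimeric C9 dioxolane ketone F1.
   - CuBr2 in DMF brominates C5, and the α-bromo-β-silyl ketone loses the bromosilane to give the C5=C6 enone F2. The silyl group here serves as a masked enone, so the C5 centre is erased.
   - Isopropylmagnesium chloride 17 with CeCl3 adds 1,2 to C4 anti to the C1 methyl to give the allylic tertiary carbinol F3.
   - BH3·THF, then NaOH and H2O2, adds H to C5 and O to C6 on the same face, opposite the C1 methyl and the allylic C4–O bond, which should give the trans-fused diol 21. C6 is then set relative to C1, whose absolute configuration the silyl group has already fixed in step 6.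

2. Step 9. Enolisation or β-hydride reduction of the hindered C4 ketone may outrun addition, or the nucleophile may add to the wrong face. The fallback sets out from ketone 16 and comes back at carbinol 18. Isopropenylmagnesium bromide with CeCl3, a smaller sp2 nucleophile, should give the isopropenyl carbinol F4, and hydrogenation of its 1,1-disubstituted alkene with H2 and RhCl(PPh3)3 in benzene should give 18 without touching the phenylsilane or the ketal.

3. Step 16. Hydride delivery to the flexible cycloheptenone may show poor or reversed facial selectivity and give the C9 epimer. The fallback sets out from enone 30 and comes back at target 32. The reduction then gives mainly the (9S) allylic alcohol F5. Mitsunobu reaction with 4-nitrobenzoic acid, PPh3 and diisopropyl azodicarboxylate inverts C9 to give the 4-nitrobenzoate F6. K2CO3 in MeOH at 0 °C then cleaves the activated nitrobenzoate and the phenolic acetate together, while the C6 4-hydroxybenzoate is protected as its phenoxide, and releases 32.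

**Further compounds**

F1 | step 7 | C9 ethylene ketal of the 6-silyl-4-ketone as C5 epimer mixture | C1C[C@H]([Si](C)(C)c3ccccc3)C2[C@](C)(CCC2=O)CC14OCCO4
F2 | step 7 | C5=C6 enone (dauc-5-en-4-one) C9 ethylene ketal | O=C1CC[C@]2(C)CC3(OCCO3)CCC=C12
F3 | step 7 | C4 isopropyl allylic carbinol, C5=C6 alkene, C9 ethylene ketal | CC(C)[C@]1(O)CC[C@]2(C)CC3(OCCO3)CCC=C12
F4 | step 9 | C4 isopropenyl carbinol, C6 silyl, C9 ethylene ketal | C1C[C@H]([Si](C)(C)c4ccccc4)[C@@H]2[C@](C)(CC[C@@]2(O)C(C)=C)CC13OCCO3
F5 | step 16 | (9S) allylic alcohol, C6 4-acetoxybenzoate | C=C1C[C@H](OC(=O)c2ccc(OC(C)=O)cc2)[C@@H]2[C@](C)(CC[C@@]2(O)C(C)C)C[C@@H]1O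
F6 | step 16 | (9R) 4-nitrobenzoate, C6 4-acetoxybenzoate | C=C1C[C@H](OC(=O)c2ccc(OC(C)=O)cc2)[C@@H]2[C@](C)(CC[C@@]2(O)C(C)C)C[C@H]1OC(=O)c1ccc(cc1)[N+](=O)[O-]
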